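The C9 carbonyl bridge of the bicyclo[2.2.2]octenone is taken back, by a 1,3-acyl shift of C9 from C11 to C14, to an oxolane-fused cyclobutanone. That ring is the intramolecular [2+2] adduct of an alkoxy(methyl)ketene (C7=C9, tethered through O6–C5 to C4) and the C26=C14 silyl enol ether. The step exploits the α-alkoxy ketone C7–C9 lying β,γ to the C13=C14 alkene, and the oxolane ring C4–C5–O6–C7–C26. In one operation it forms C7–C26 and C9–C14, closes the oxolane and the four-membered ring, and sets C7, C14 and C26 from C4. The precursor is the lactate-ether acid chloride of a (2S)-chromenone carrying a 5-silyloxy dienol ether.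

Key step: step 11

Remark: atom labels C1–O27 follow the atom order of the target SMILES; bicyclic intermediates carry chromene locants (C2 = C18, C4 = C15, C5 = C26, C6 = C4, C8 = C11). TBS = tert-butyldimethylsilyl.
Remark: C7 becomes planar in the ketene, so the lactate configuration is not transmitted; the (S)-ester only keeps the intermediates single diastereomers.
Remark: a flavanone-type pyranone opens by E1cB at C3 under strong base, so carbanion chemistry is finished before that ring exists or is confined to the uniquely acidic C8–H; the C6 epimers are separated, not equilibrated.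
Remark: compounds 1, 3 and 5 are taken as commercially available.

Step 1
Reactants: 1 benzyl (S)-lactate
Product: 2 benzyl (2S)-2-(chloromethoxy)propanoate
Conditions: (CH2O)n, TMSCl, CH2Cl2, 0 °C → rt; used crude
Reagents that add atoms: paraformaldehyde (formaldehyde), C=O; chlorotrimethylsilane, C[Si](C)(C)Cl
Why: Chloromethyl ether formation (hemiformal, then capture of the oxocarbenium ion by chloride) is standard for secondary alcohols and does not involve the α-stereocentre.

Step 2
Reactants: 3 dimedone; 2 benzyl (2S)-2-(chloromethoxy)propanoate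
Product: 4 benzyl (2S)-2-[(2,2-dimethyl-4,6-dioxocyclohexyl)methoxy]propanoate (both ring epimers)
Conditions: LDA (2.2 equiv), THF/DMPU, −78 → 0 °C; then 2, −78 °C; aq NH4Cl
Reagents that add atoms: none
Why: γ-Alkylation of a 1,3-diketone dianion: the second deprotonation gives a C4 carbanion far more nucleophilic than the enolate oxygens, which the chloromethyl ether should alkylate cleanly; the new ring stereocentre forms without control and both epimers are carried on.

Step 3
Reactants: 5 ethyl (3S)-3-hydroxy-3-phenylpropanoate
Product: 6 ethyl (3S)-3-(TBS-oxy)-3-phenylpropanoate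
Conditions: TBSCl, imidazole, DMF, rt
Reagents that add atoms: tert-butyldimethylsilyl chloride, CC(C)(C)[Si](C)(C)Cl
Why: Routine silylation of a secondary alcohol, with retention at the benzylic centre that later becomes C18.

Step 4
Reactants: 6 ethyl (3S)-3-(TBS-oxy)-3-phenylpropanoate
Product: 7 (3S)-3-(TBS-oxy)-3-phenylpropanoic acid
Conditions: LiOH, THF/H2O, 0 °C → rt; then 1 M HCl to pH 3
Reagents that add atoms: lithium hydroxide, [Li+].[OH-]
Why: Saponification (acyl–oxygen cleavage) under conditions mild enough to keep the β-silyloxy group; no stereocentre is touched.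

Step 5
Reactants: 4 benzyl (2S)-2-[(2,2-dimethyl-4,6-dioxocyclohexyl)methoxy]propanoate; 7 (3S)-3-(TBS-oxy)-3-phenylpropanoic acid
Product: 9 benzyl (2S)-2-({5-[(3S)-3-(TBS-oxy)-3-phenylpropanoyl]-2,2-dimethyl-4,6-dioxocyclohexyl}methoxy)propanoate (enol form; both ring epimers), via enol ester 8 (not isolated)
Conditions: DCC, DMAP (1.2 equiv), CH2Cl2, 0 °C → rt
Reagents that add atoms: none
Why: Carbodiimide C-acylation of a cyclic 1,3-dione: the enol ester formed first is isomerised by DMAP (O→C acyl transfer) to the chelated 2-acyl trione, and existing stereocentres are unaffected.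

Step 6
Reactants: 9 the 2-acyl trione
Product: 11 benzyl (2S)-2-{[(2S,6R)-7,7-dimethyl-4,5-dioxo-2-phenyl-3,4,5,6,7,8-hexahydro-2H-chromen-6-yl]methoxy}propanoate, via hydroxy trione 10 (not isolated)
Conditions: HF·pyridine, THF, 0 °C → rt; then TsOH·H2O (cat.), 4 Å MS, CH2Cl2, rt; chromatographic removal of the (2S,6S) epimer
Reagents that add atoms: none
Why: Cyclodehydration of a δ-hydroxy-β-diketone to a 2,3-dihydro-4H-pyran-4-one: the freed benzylic alcohol should add to the vinylogous-acid carbon next to the unsubstituted ring CH2 (the other is shielded by the branched C6) and lose water; the C2–O bond is never broken, so (S) is retained, and because C6 is not controlled the (2S,6S) epimer is removed here.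

Step 7
Reactants: 11 the (2S,6R)-chromenedione ester
Product: 14 benzyl (2S)-2-{[(2S,6R)-7,7-dimethyl-8-methylidene-4,5-dioxo-2-phenyl-3,4,5,6,7,8-hexahydro-2H-chromen-6-yl]methoxy}propanoate, via Mannich base 12 (not isolated), via ammonium iodide 13 (not isolated)
Conditions: CH2=NMe2+ I− (1.2 equiv), DBU (1.2 equiv), CH2Cl2, 0 °C → rt; then MeI; then aq NaHCO3
Reagents that add atoms: N,N-dimethylmethyleneiminium iodide, C=[N+](C)C.[I-]
Why: Mannich reaction followed by elimination of the quaternised amine: C8–H2 is the only C–H acid within reach of DBU because its conjugate base is a vinylogous β-diketonate, so aminomethylation should occur at C8 and not at C3 or C6, and loss of NMe3 gives the exocyclic alkene without touching C2 or C6.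

Step 8
Reactants: 14 the 8-methylidene ester
Product: 15 (2S)-2-{[(2S,6R)-7,7,8-trimethyl-4,5-dioxo-2-phenyl-3,4,5,6,7,8-hexahydro-2H-chromen-6-yl]methoxy}propanoic acid (both C8 epimers)
Conditions: H2 (1 atm), 5% Pd/C, EtOAc, rt; stopped after 2 equiv H2
Reagents that add atoms: none
Why: Heterogeneous hydrogenation saturates the unhindered 1,1-disubstituted alkene and hydrogenolyses the benzyl ester in the same operation, while the tetrasubstituted vinylogous-ester alkene is inert; C8 forms as an epimer mixture that is planarised again in step 9, and the hydrogen uptake is limited to spare the benzylic C2–O bond.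

Step 9
Reactants: 15 the keto acid
Product: 16 TBS (2S)-2-{[(2S,6R)-5-(TBS-oxy)-7,7,8-trimethyl-4-oxo-2-phenyl-2,3,6,7-tetrahydro-4H-chromen-6-yl]methoxy}propanoate
Conditions: TBSCl (2.3 equiv), DBU (2.3 equiv), CH2Cl2, 0 °C → rt; pentane, filtration under Ar; used crude
Reagents that add atoms: tert-butyldimethylsilyl chloride, CC(C)(C)[Si](C)(C)Cl
Why: Amidine-mediated silylation of O–H and C–H acids: DBU converts the acid into its silyl ester and can deprotonate only C8–H (vinylogous β-diketone acidity, far above C3–H and C6–H), and the dienolate is O-silylated to the 5-silyloxy dienol ether, any O4-silylated isomer being expected to equilibrate by 1,5-O→O silyl migration.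

Step 10
Reactants: 16 the bis-silyl compound
Product: 17 (2S)-2-{[(2S,6R)-5-(TBS-oxy)-7,7,8-trimethyl-4-oxo-2-phenyl-2,3,6,7-tetrahydro-4H-chromen-6-yl]methoxy}propanoyl chloride
Conditions: (COCl)2 (1.05 equiv), DMF (cat.), CH2Cl2, 0 °C → rt; volatiles removed; used at once
Reagents that add atoms: oxalyl chloride, O=C(Cl)C(Cl)=O
Why: Silyl esters are converted by oxalyl chloride/catalytic DMF into acid chlorides with release of volatile TBSCl and no free HCl, which the acid-labile dienol ether should tolerate; no stereocentre is involved.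

Step 11
Reactants: 17 the acid chloride
Product: 19 oxolane-fused 2-acyl-2-vinylcyclobutanone (4R,7S,14R,18S,26R; O27-TBS), via ketene 18 (not isolated)
Conditions: slow addition of 17 to Et3N (3 equiv), toluene, 80 °C, final concentration about 5 mM
Reagents that add atoms: none
Why: Et3N removes HCl from the α-alkoxy acid chloride to give alkoxy(methyl)ketene 18, whose electrophilic central carbon C9 is attacked by C14, the nucleophilic terminus of the C26=C14 silyl enol ether, while C7 captures the silyloxy-stabilised positive charge developing at C26 (asynchronous, orthogonal ketene [2+2]). The closest known reaction type is the intramolecular cycloaddition of (3-butenyloxy)ketenes to 2-oxabicyclo[3.2.0]heptan-7-ones, together with the [2+2] of ketenes with silyl enol ethers. The oxolane closes in a 5-exo-trig sense (C7 onto C26, the only mode the O6–C5–C4 tether permits), and the cyclobutanone closes through C9–C14 as the second bond of the cycloaddition, necessarily cis-fused. C26 and C7 are set by C4, whose tether can deliver the ketene only to the ring face that carries C5, and C14 follows from suprafacial addition to the alkene, C9 ending on the same face as C7. The step needs intramolecular reaction to beat ketene dimerisation (slow addition, high dilution) and [2+2] at C26=C14 to beat attack at the diene terminus C11; the short tether secures the former mode, and a formal [4+2] across C26/C11 would simply give 20 directly.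

Step 12
Reactants: 19 the cyclobutanone
Product: 20 O27-TBS ether of the target (4R,7S,11R,18S,26R)
Conditions: hν (350 nm, Pyrex), degassed benzene, rt, monitored to full conversion of 19
Reagents that add atoms: none
Why: Photochemical 1,3-acyl shift of a β,γ-unsaturated ketone: n→π* excitation cleaves the strained C9–C14 bond (Norrish type I) to an acyl–allyl radical pair that should recombine at C11 on the face already held by C7, which fixes C11, driven by release of cyclobutanone strain and return of the vinylogous ester; the silyl ether is kept so that no C26 alkoxide can open the cyclobutanone by retro-aldol cleavage.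

Step 13
Reactants: 20 the silyl ether
Product: 21 CNP0322161.1 (target; 4R,7S,11R,18S,26R)
Conditions: HF·pyridine, pyridine, THF, 0 °C → rt (or 48% aq HF, MeCN)
Reagents that add atoms: none
Why: Acidic fluoride desilylation of the bridgehead tertiary silyl ether; the carbinol cannot ionise or eliminate at a bridgehead, and non-basic conditions avoid retro-aldol cleavage of the β-hydroxy ketone and opening of the pyranone at C18.

Compound list
1 | benzyl (2S)-2-hydroxypropanoate (benzyl (S)-lactate) | C[C@H](O)C(=O)OCc1ccccc1 | starting material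
2 | benzyl (2S)-2-(chloromethoxy)propanoate | C[C@H](OCCl)C(=O)OCc1ccccc1 | intermediate
3 | dimedone (5,5-dimethylcyclohexane-1,3-dione) | CC1(C)CC(=O)CC(=O)C1 | starting material
4 | benzyl (2S)-2-[(2,2-dimethyl-4,6-dioxocyclohexyl)methoxy]propanoate, both ring epimers | CC1(C)CC(=O)CC(=O)C1CO[C@@H](C)C(=O)OCc1ccccc1 | intermediate
5 | ethyl (3S)-3-hydroxy-3-phenylpropanoate | CCOC(=O)C[C@H](O)c1ccccc1 | starting material
6 | ethyl (3S)-3-(TBS-oxy)-3-phenylpropanoate | CCOC(=O)C[C@H](O[Si](C)(C)C(C)(C)C)c1ccccc1 | intermediate
7 | (3S)-3-(TBS-oxy)-3-phenylpropanoic acid | OC(=O)C[C@H](O[Si](C)(C)C(C)(C)C)c1ccccc1 | intermediate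
8 | enol ester of 4 with 7 (O-acyl on the less hindered enol oxygen; ring epimers) | CC1(C)CC(OC(=O)C[C@H](O[Si](C)(C)C(C)(C)C)c2ccccc2)=CC(=O)C1CO[C@@H](C)C(=O)OCc1ccccc1 | intermediate
9 | 2-acyl trione: benzyl (2S)-2-({5-[(3S)-3-(TBS-oxy)-3-phenylpropanoyl]-2,2-dimethyl-4,6-dioxocyclohexyl}methoxy)propanoate, enol form, ring epimers | CC1(C)CC(O)=C(C(=O)C[C@H](O[Si](C)(C)C(C)(C)C)c2ccccc2)C(=O)C1CO[C@@H](C)C(=O)OCc1ccccc1 | intermediate
10 | hydroxy trione (9 without the silyl group; (3S)-carbinol) | CC1(C)CC(O)=C(C(=O)C[C@H](O)c2ccccc2)C(=O)C1CO[C@@H](C)C(=O)OCc1ccccc1 | intermediate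
11 | benzyl (2S)-2-{[(2S,6R)-7,7-dimethyl-4,5-dioxo-2-phenyl-3,4,5,6,7,8-hexahydro-2H-chromen-6-yl]methoxy}propanoate | O=C1C[C@@H](c2ccccc2)OC2=C1C(=O)[C@@H](CO[C@@H](C)C(=O)OCc1ccccc1)C(C)(C)C2 | intermediate
12 | Mannich base: 8-(dimethylaminomethyl) derivative of 11 (C8 epimers) | O=C1C[C@@H](c2ccccc2)OC2=C1C(=O)[C@@H](CO[C@@H](C)C(=O)OCc1ccccc1)C(C)(C)C2CN(C)C | intermediate
13 | ammonium iodide: 8-(trimethylammoniomethyl) derivative of 11, iodide | O=C1C[C@@H](c2ccccc2)OC2=C1C(=O)[C@@H](CO[C@@H](C)C(=O)OCc1ccccc1)C(C)(C)C2C[N+](C)(C)C.[I-] | intermediate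
14 | benzyl (2S)-2-{[(2S,6R)-7,7-dimethyl-8-methylidene-4,5-dioxo-2-phenyl-3,4,5,6,7,8-hexahydro-2H-chromen-6-yl]methoxy}propanoate | O=C1C[C@@H](c2ccccc2)OC2=C1C(=O)[C@@H](CO[C@@H](C)C(=O)OCc1ccccc1)C(C)(C)C2=C | intermediate
15 | (2S)-2-{[(2S,6R)-7,7,8-trimethyl-4,5-dioxo-2-phenyl-3,4,5,6,7,8-hexahydro-2H-chromen-6-yl]methoxy}propanoic acid, C8 epimers | O=C1C[C@@H](c2ccccc2)OC2=C1C(=O)[C@@H](CO[C@@H](C)C(O)=O)C(C)(C)C2C | intermediate
16 | TBS (2S)-2-{[(2S,6R)-5-(TBS-oxy)-7,7,8-trimethyl-4-oxo-2-phenyl-2,3,6,7-tetrahydro-4H-chromen-6-yl]methoxy}propanoate | CC1=C2O[C@H](c3ccccc3)CC(=O)C2=C(O[Si](C)(C)C(C)(C)C)[C@@H](CO[C@@H](C)C(=O)O[Si](C)(C)C(C)(C)C)C1(C)C | intermediate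
17 | (2S)-2-{[(2S,6R)-5-(TBS-oxy)-7,7,8-trimethyl-4-oxo-2-phenyl-2,3,6,7-tetrahydro-4H-chromen-6-yl]methoxy}propanoyl chloride (key-step precursor) | CC1=C2O[C@H](c3ccccc3)CC(=O)C2=C(O[Si](C)(C)C(C)(C)C)[C@@H](CO[C@@H](C)C(Cl)=O)C1(C)C | intermediate
18 | alkoxy(methyl)ketene derived from 17 | CC1=C2O[C@H](c3ccccc3)CC(=O)C2=C(O[Si](C)(C)C(C)(C)C)[C@@H](COC(C)=C=O)C1(C)C | intermediate
19 | oxolane-fused 2-acyl-2-vinylcyclobutanone, (4R,7S,14R,18S,26R), O27-TBS (key-step product) | CC1(C)[C@@H]2CO[C@]3(C)C(=O)[C@@]4(C(=O)C[C@@H](c5ccccc5)OC4=C1C)[C@]23O[Si](C)(C)C(C)(C)C | intermediate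
20 | O27-TBS ether of the target, (4R,7S,11R,18S,26R) | CC1(C)[C@@H]2CO[C@]3(C)C(=O)[C@@]1(C)C1=C(C(=O)C[C@@H](c4ccccc4)O1)[C@]23O[Si](C)(C)C(C)(C)C | intermediate
21 | CNP0322161.1, (4R,7S,11R,18S,26R) | CC1(C)[C@@H]2CO[C@]3(C)C(=O)[C@@]1(C)C1=C(C(=O)C[C@@H](c4ccccc4)O1)[C@]23O | target

Total step count: 13.
Longest linear sequence: 11 steps (1 → 2 → 4 → 9 → 11 → 14 → 15 → 16 → 17 → 19 → 20 → 21; the branch from 5 is equally long).

Steps most likely to fail (no step goes beyond known reaction types, so they are ordered by risk):

Step 11. The process at risk is bimolecular consumption of ketene 18 (dimerisation, acylation of a second molecule) outrunning a cycloaddition that the acyl group on C14 slows. The fallback replaces the ketene by the more electrophilic keteniminium ion in an intramolecular keteniminium–alkene [2+2]. It sets out from acid 15, which is coupled with pyrrolidine (EDC, HOBt) to the pyrrolidine amide F1. TBSCl/DBU, as in step 9, should then give the 5-silyloxy dienol ether amide F2. Tf2O with 2,6-di-tert-butyl-4-methylpyridine in CH2Cl2 converts the amide into the keteniminium triflate F3, which should add across C26=C14 to the cyclobutaniminium triflate F4. Aqueous NaHCO3 hydrolyses this salt to cyclobutanone 19, where the route is rejoined.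

Step 9. The process at risk is slow or misdirected deprotonation (C3 instead of C8, followed by E1cB opening of the pyranone), and then, in step 10, attack of the chlorinating species on the finished dienol ether. The fallback inverts the order and changes the enolisation mode. It sets out from acid 15, which is converted under neutral conditions with 1-chloro-N,N,2-trimethylprop-1-en-1-amine into the keto acid chloride F5. Soft enolisation with TBSOTf/2,6-lutidine at −78 → −30 °C then installs the dienol ether under Lewis-acidic, equilibrating conditions; the base is too hindered and weak to dehydrochlorinate the acid chloride. This delivers 17 directly, bypassing 16.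

Step 12. The process at risk is secondary photochemistry of the acyl–allyl radical pair or of the product (decarbonylation, reverse shift, ketene extrusion). The fallback leaves the excited-state manifold and promotes the same 1,3-shift in the ground state by Lewis-acid ionisation (MeAlCl2 or TMSOTf, CH2Cl2, −78 → 0 °C), a known ring expansion of 2-vinylcyclobutanones. The acylium/dienolate pair recombines at C11. It sets out from 19 and returns at 20 without any new compound (F0).

Further compounds
F1 | step 11 | pyrrolidine amide of acid 15 (C8 epimers) | O=C1C[C@@H](c2ccccc2)OC2=C1C(=O)[C@@H](CO[C@@H](C)C(=O)N1CCCC1)C(C)(C)C2C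
F2 | step 11 | 5-silyloxy dienol ether of amide F1 | CC1=C2O[C@H](c3ccccc3)CC(=O)C2=C(O[Si](C)(C)C(C)(C)C)[C@@H](CO[C@@H](C)C(=O)N2CCCC2)C1(C)C
F3 | step 11 | keteniminium triflate from F2 | CC1=C2O[C@H](c3ccccc3)CC(=O)C2=C(O[Si](C)(C)C(C)(C)C)[C@@H](COC(C)=C=[N+]2CCCC2)C1(C)C.[O-]S(=O)(=O)C(F)(F)F
F4 | step 11 | cyclobutaniminium triflate (iminium analogue of 19) | CC1(C)[C@@H]2CO[C@]3(C)C(=[N+]6CCCC6)[C@@]4(C(=O)C[C@@H](c5ccccc5)OC4=C1C)[C@]23O[Si](C)(C)C(C)(C)C.[O-]S(=O)(=O)C(F)(F)F
F5 | step 9 | acid chloride of keto acid 15 (C8 epimers) | O=C1C[C@@H](c2ccccc2)OC2=C1C(=O)[C@@H](CO[C@@H](C)C(Cl)=O)C(C)(C)C2C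
F0 | step 12 | none | none
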